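**Retrosynthetic overview**
- The enone C=C is cut last (Claisen–Schmidt) into 4-hydroxybenzaldehyde and the (S)-dihydrobenzofuranyl methyl ketone, with no protecting groups.
- The dihydrofuran C2–O bond is cut to an (R)-secondary/tertiary diol side chain on phloroacetophenone; ring closure is a Mitsunobu inversion through the non-chelated 4-OH.
- The (R)-carbinol comes from the α-hydroxy ketone ArCH2–CO–CMe2OH by hydroxyl-directed asymmetric hydrogenation, which sets the only stereocentre.
- Key C–C bond (aryl C3a–C3H2): the phloroacetophenone ring carbon attacks the α-carbon of 3-hydroxy-3-methylbutan-2-one, made electrophilic as its α-bromide (enolonium equivalent). Two natively nucleophilic carbons are joined, and this replaces the usual prenylation/epoxidation.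
- Ring order: both benzene rings are bought; the dihydrofuran is the only ring built (step 4), then the enone (step 5).

Assumption: the commercial monohydrate of 2,4,6-trihydroxyacetophenone is dried before use, and a numbered reactant is not listed again as a reagent.

**Route**

Step 1
Reactants: 1 3-hydroxy-3-methylbutan-2-one
Product: 2 1-bromo-3-hydroxy-3-methylbutan-2-one
Conditions: Br2 (1.0 equiv), MeOH, 0 °C to rt, 3 h
Reagents that add atoms: bromine, BrBr
Why: Acid-catalysed α-bromination of a ketone through its enol: the carbinol carbon bears no hydrogen, so enolisation and bromination can occur only at the methyl group, and one equivalent of Br2 stops at the monobromide that serves as the enolonium equivalent.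

Step 2
Reactants: 3 1-(2,4,6-trihydroxyphenyl)ethan-1-one; 2 1-bromo-3-hydroxy-3-methylbutan-2-one
Product: 4 1-[2,4,6-trihydroxy-3-(3-hydroxy-3-methyl-2-oxobutyl)phenyl]ethan-1-one
Conditions: 3 (1.5 equiv), LiOH·H2O (1.5 equiv), H2O/CF3CH2OH 1:1, 0 °C; 2 (1.0 equiv) added over 2 h, then rt, 12 h; AcOH to pH 5
Reagents that add atoms: none
Why: Reversed-polarity α-arylation of a ketone (Kornblum-type C-alkylation of an ambident phenoxide): bromoketone 2 is the a2 (enolonium) synthon of ketone 1 and is attacked in an SN2 step by the enol-like ring carbon C3 of the phloroacetophenone monoanion, the hydrogen-bonding water/CF3CH2OH medium shielding the phenoxide oxygen so that alkylation goes to carbon, the hindered carbonyl of 2 disfavouring Feist–Benary-type carbonyl attack, C3 and C5 being equivalent and excess 3 limiting dialkylation; no stereocentre is formed.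

Step 3
Reactants: 4 1-[2,4,6-trihydroxy-3-(3-hydroxy-3-methyl-2-oxobutyl)phenyl]ethan-1-one
Product: 5 1-{3-[(2R)-2,3-dihydroxy-3-methylbutyl]-2,4,6-trihydroxyphenyl}ethan-1-one
Conditions: H2 (50 atm), Ru2Cl4[(R)-BINAP]2(NEt3) (1 mol %), MeOH, 40 °C, 24 h
Reagents that add atoms: none
Why: Hydroxyl-directed asymmetric hydrogenation of an α-hydroxy ketone (Noyori BINAP–ruthenium hydrogenation): the tertiary OH and the ketone chelate ruthenium in a five-membered ring and hydride is delivered to one face, the (R)-BINAP complex giving the (2R)-carbinol by the same sense as hydroxyacetone to (R)-propane-1,2-diol, while the strongly hydrogen-bonded, electron-rich aryl methyl ketone is left untouched.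

Step 4
Reactants: 5 1-{3-[(2R)-2,3-dihydroxy-3-methylbutyl]-2,4,6-trihydroxyphenyl}ethan-1-one
Product: 7 1-[(2S)-4,6-dihydroxy-2-(2-hydroxypropan-2-yl)-2,3-dihydro-1-benzofuran-5-yl]ethan-1-one, via oxyphosphonium zwitterion 6 (not isolated)
Conditions: PPh3 (1.3 equiv) and diisopropyl azodicarboxylate (1.3 equiv) premixed, THF (0.02 M), 0 °C to rt
Reagents that add atoms: none
Why: Intramolecular Mitsunobu etherification: only the secondary alcohol is activated (6), the most acidic, non-chelated 4-OH para to the acetyl group is the pronucleophile and closes the dihydrofuran ring by 5-exo-tet SN2 attack with inversion, (2R)-carbinol to (2S)-ether, the tertiary alcohol and the two chelated phenols staying unreactive and the preformed betaine keeping free azodicarboxylate away from the electron-rich ring.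

Step 5
Reactants: 7 1-[(2S)-4,6-dihydroxy-2-(2-hydroxypropan-2-yl)-2,3-dihydro-1-benzofuran-5-yl]ethan-1-one; 8 4-hydroxybenzaldehyde
Product: 10 (2E)-1-[(2S)-4,6-dihydroxy-2-(2-hydroxypropan-2-yl)-2,3-dihydro-1-benzofuran-5-yl]-3-(4-hydroxyphenyl)prop-2-en-1-one, via aldol adduct 9 (not isolated)
Conditions: LiN(SiMe3)2 (6.5 equiv), THF, −78 °C to rt, 16 h; then 1 M HCl, 0 °C
Reagents that add atoms: none
Why: Claisen–Schmidt (crossed aldol) condensation run on the lithium polyanion: excess LiN(SiMe3)2 removes all OH protons and then an acetyl CH3 proton, the enolate adds to the aldehyde (9) and E1cB loss of hydroxide gives the conjugated (E)-enone under thermodynamic control; the C2 stereocentre carries no acidic hydrogen and is not touched, and a cold, brief acidic quench avoids closure to the flavanone.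

**Compound list**

1 | 3-hydroxy-3-methylbutan-2-one | CC(=O)C(C)(C)O | starting material
2 | 1-bromo-3-hydroxy-3-methylbutan-2-one | CC(C)(O)C(=O)CBr | intermediate
3 | 1-(2,4,6-trihydroxyphenyl)ethan-1-one (2,4,6-trihydroxyacetophenone) | CC(=O)c1c(O)cc(O)cc1O | starting material
4 | 1-[2,4,6-trihydroxy-3-(3-hydroxy-3-methyl-2-oxobutyl)phenyl]ethan-1-one | CC(=O)c1c(O)cc(O)c(CC(=O)C(C)(C)O)c1O | intermediate
5 | 1-{3-[(2R)-2,3-dihydroxy-3-methylbutyl]-2,4,6-trihydroxyphenyl}ethan-1-one | CC(C)(O)[C@H](O)Cc1c(O)cc(O)c(C(C)=O)c1O | intermediate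
6 | {[(2R)-1-(3-acetyl-2,4-dihydroxy-6-oxidophenyl)-3-hydroxy-3-methylbutan-2-yl]oxy}triphenylphosphonium (zwitterion, not isolated) | CC(C)(O)[C@H](O[P+](c1ccccc1)(c1ccccc1)c1ccccc1)Cc1c([O-])cc(O)c(C(C)=O)c1O | intermediate
7 | 1-[(2S)-4,6-dihydroxy-2-(2-hydroxypropan-2-yl)-2,3-dihydro-1-benzofuran-5-yl]ethan-1-one | CC(C)(O)[C@@H]1Cc2c(cc(O)c(C(C)=O)c2O)O1 | intermediate
8 | 4-hydroxybenzaldehyde | O=Cc1ccc(O)cc1 | starting material
9 | 1-[(2S)-4,6-dihydroxy-2-(2-hydroxypropan-2-yl)-2,3-dihydro-1-benzofuran-5-yl]-3-hydroxy-3-(4-hydroxyphenyl)propan-1-one (aldol adduct, both carbinol epimers, not isolated) | CC(C)(O)[C@@H]1Cc2c(cc(O)c(C(=O)CC(O)c3ccc(O)cc3)c2O)O1 | intermediate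
10 | (2E)-1-[(2S)-4,6-dihydroxy-2-(2-hydroxypropan-2-yl)-2,3-dihydro-1-benzofuran-5-yl]-3-(4-hydroxyphenyl)prop-2-en-1-one | CC(C)(O)[C@@H]1Cc2c(cc(O)c(C(=O)/C=C/c3ccc(O)cc3)c2O)O1 | target

**Step count and risks**

Total steps: 5. Longest linear sequence: 5 (1 → 2 → 4 → 5 → 7 → 10).

Steps most likely to fail:

Step 2 (C- versus O-alkylation and dialkylation of the free triphenol). The fallback sets out from 3 and comes back at 4. Mannich aminomethylation of 3 (37 % aq. CH2O, Me2NH, EtOH, rt) gives 1-{3-[(dimethylamino)methyl]-2,4,6-trihydroxyphenyl}ethan-1-one F1. Heating F1 with 2-hydroxy-2-methylpropanal, 3-benzyl-5-(2-hydroxyethyl)-4-methylthiazolium chloride (20 mol %) and Et3N in dioxane at 80 °C releases the ortho-quinone methide by loss of Me2NH. The Breslow intermediate of the aldehyde (an acyl anion equivalent) adds to the exocyclic CH2 in a Stetter-type 1,4-addition and gives 4. The bond formed is now C2–C3, again with reversed polarity, and O-alkylation is excluded because the ring carbon is already substituted in the Mannich step.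

Step 4 (4-OH versus chelated 2-OH as nucleophile, epoxide formation through the tertiary OH that would erode the ee, amination of the ring by the azodicarboxylate). The fallback sets out from 5 and comes back at 7. Ac2O (3.2 equiv) in pyridine at 0 °C acetylates the three phenols and gives 2-acetyl-4-[(2R)-2,3-dihydroxy-3-methylbutyl]benzene-1,3,5-triyl triacetate F3. MsCl/Et3N (CH2Cl2, −20 °C) sulfonylates only the secondary alcohol and gives 2-acetyl-4-[(2R)-3-hydroxy-2-(methanesulfonyloxy)-3-methylbutyl]benzene-1,3,5-triyl triacetate F4. K2CO3 in MeOH at rt removes the aryl acetates, and the liberated 4-phenoxide displaces the mesylate (5-exo-tet, inversion) to give 7.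

Step 3 (rate and enantioselectivity on a hindered, polyphenolic α-hydroxy ketone; possible acid-promoted cyclodehydration of 4 to a benzofuran). The fallback sets out from 4 and comes back at 5. NaBH4 (MeOH, 0 °C) reduces only the aliphatic ketone and gives the racemic diol, that is 5 together with its enantiomer 1-{3-[(2S)-2,3-dihydroxy-3-methylbutyl]-2,4,6-trihydroxyphenyl}ethan-1-one F2. Preparative supercritical-fluid chromatography on an amylose tris(3,5-dimethylphenylcarbamate) phase separates the two and returns enantiopure 5. The stereocentre is then secured by resolution instead of by asymmetric catalysis.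

**Further compounds**

F1 | step 2 | 1-{3-[(dimethylamino)methyl]-2,4,6-trihydroxyphenyl}ethan-1-one | CC(=O)c1c(O)cc(O)c(CN(C)C)c1O
F2 | step 3 | 1-{3-[(2S)-2,3-dihydroxy-3-methylbutyl]-2,4,6-trihydroxyphenyl}ethan-1-one | CC(C)(O)[C@@H](O)Cc1c(O)cc(O)c(C(C)=O)c1O
F3 | step 4 | 2-acetyl-4-[(2R)-2,3-dihydroxy-3-methylbutyl]benzene-1,3,5-triyl triacetate | CC(C)(O)[C@H](O)Cc1c(OC(C)=O)cc(OC(C)=O)c(C(C)=O)c1OC(C)=O
F4 | step 4 | 2-acetyl-4-[(2R)-3-hydroxy-2-(methanesulfonyloxy)-3-methylbutyl]benzene-1,3,5-triyl triacetate | CC(C)(O)[C@H](OS(C)(=O)=O)Cc1c(OC(C)=O)cc(OC(C)=O)c(C(C)=O)c1OC(C)=O
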